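**Strategy**

The 2,2-dimethyl-2H-pyran ring fused to ring B is cut at both of its bonds to the arene, C4–C4a and O1–C8a, which sit on the vicinal ring-B carbons C3' and C4'. This pattern is the signature of an aryne taking up a C=O group: an aryne at C3'≡C4' and 3-methylbut-2-enal give, by [2+2] addition, 4π opening and oxa-6π closure, the whole pyran ring in one operation. The precursor is a gallate-derived ortho-silyl tris(triflate); the triflate beside the aryne steers the addition and later becomes the prenyl group, the outer one the acetyl handle for an aldol, transfer-hydrogenation and Mitsunobu flavan synthesis, and a final Claisen rearrangement sets the 1,1-dimethylallyl group.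

Key step: step 6

Remark: ring B is numbered C1' (bearing the chroman) to C6'; C2' carries the prenyl group, C3' and C4' the pyran carbon and oxygen, C5' the hydroxyl group. Compounds 1, 9 and 18 are taken as purchasable.

**Route**

Step 1
Reactants: 1 3,4,5-tris(benzyloxy)benzaldehyde
Product: 3 3,4,5-tris(benzyloxy)phenol, via aryl formate 2 (not isolated)
Conditions: mCPBA, CH2Cl2, 0 °C to rt; then K2CO3 (cat.), MeOH, rt
Reagents that add atoms: 3-chloroperoxybenzoic acid, O=C(OO)c1cccc(Cl)c1
Why: Baeyer–Villiger (Dakin-type) oxidation, in which the electron-rich trialkoxyaryl group migrates in preference to hydride and formate 2 is transesterified by methanol to the phenol.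

Step 2
Reactants: 3 3,4,5-tris(benzyloxy)phenol
Product: 4 1,2,3-tris(benzyloxy)-5-(methoxymethoxy)benzene
Conditions: NaH, MOMCl, THF, 0 °C to rt
Reagents that add atoms: chloromethyl methyl ether, COCCl
Why: Williamson-type O-alkylation of the sodium phenoxide; the acetal directs the metalation of step 3 and should survive hydrogenolysis, triflation and fluoride.

Step 3
Reactants: 4 1,2,3-tris(benzyloxy)-5-(methoxymethoxy)benzene
Product: 6 [2,3,4-tris(benzyloxy)-6-(methoxymethoxy)phenyl]trimethylsilane, via aryllithium 5 (not isolated)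
Conditions: n-BuLi, TMEDA, THF, −78 to 0 °C; then Me3SiCl, −78 °C to rt
Reagents that add atoms: chlorotrimethylsilane, C[Si](C)(C)Cl
Why: Directed ortho-metalation; the two positions between the methoxymethoxy group and a benzyloxy group are equivalent by symmetry, so lithiation to 5 and silylation should give a single product.

Step 4
Reactants: 6 [2,3,4-tris(benzyloxy)-6-(methoxymethoxy)phenyl]trimethylsilane
Product: 7 5-(methoxymethoxy)-4-(trimethylsilyl)benzene-1,2,3-triol
Conditions: H2 (1 atm), 10% Pd/C, EtOAc/MeOH, rt; used at once under argon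
Reagents that add atoms: none
Why: Hydrogenolysis of the three benzyl ethers over Pd/C, which should leave the aryl–silicon bond and the acetal untouched.

Step 5
Reactants: 7 5-(methoxymethoxy)-4-(trimethylsilyl)benzene-1,2,3-triol
Product: 8 5-(methoxymethoxy)-4-(trimethylsilyl)benzene-1,2,3-triyl tris(trifluoromethanesulfonate)
Conditions: Tf2O, pyridine, CH2Cl2, −40 to 0 °C
Reagents that add atoms: trifluoromethanesulfonic anhydride, O=S(=O)(OS(=O)(=O)C(F)(F)F)C(F)(F)F
Why: O-sulfonylation of all three phenols gives the ortho-silylaryl triflate needed for fluoride-induced aryne formation and two further triflates for the later cross-couplings.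

Step 6
Reactants: 8 5-(methoxymethoxy)-4-(trimethylsilyl)benzene-1,2,3-triyl tris(trifluoromethanesulfonate); 9 3-methylbut-2-enal
Product: 13 8-(methoxymethoxy)-2,2-dimethyl-2H-chromene-5,6-diyl bis(trifluoromethanesulfonate), via aryne 10 (not isolated), via benzoxete 11 (not isolated), via ortho-quinone methide 12 (not isolated)
Conditions: CsF (3 equiv), 9 (5 equiv), MeCN, rt
Reagents that add atoms: none
Why: Fluoride removes the silyl group at C4' and the C3' triflate leaves (the acetal oxygen on the other side cannot), so only aryne 10 forms; the carbonyl oxygen of the enal adds to C4' and C3' closes onto the carbonyl carbon (formal [2+2]) to benzoxete 11, whose 4π electrocyclic opening gives ortho-quinone methide 12, which closes by oxa-6π electrocyclisation to the 2H-pyran ring. This is the known aryne/α,β-unsaturated aldehyde route to 2H-chromenes, a relative of aryne insertion into formamide C=O bonds. The four-membered ring is closed by the stepwise polar [2+2] addition and reopened, and the pyran ring is closed by a thermal disrotatory 6π electrocyclisation that forms the O–CMe2 bond; no stereocentre remains because the benzoxete carbon becomes sp2. The step needs the oxygen to bond to C4' and not to C3': the triflyloxy group at C2' is a stronger σ-acceptor than the acetal oxygen at C5' and should make C4' the more electrophilic aryne terminus, as 3-triflyloxyarynes take nucleophiles at the remote carbon, and the aryl anion so formed is trapped by the adjacent oxocarbenium carbon faster than it expels triflate. Excess enal and the intramolecular 6π closure should keep 12 from capturing a second aryne.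

Step 7
Reactants: 13 8-(methoxymethoxy)-2,2-dimethyl-2H-chromene-5,6-diyl bis(trifluoromethanesulfonate)
Product: 16 6-acetyl-8-hydroxy-2,2-dimethyl-2H-chromen-5-yl trifluoromethanesulfonate, via enol ether 14 (not isolated), via methoxymethyl ether ketone 15 (not isolated)
Conditions: tributyl(1-ethoxyethenyl)stannane (1.05 equiv), Pd(PPh3)4 (5 mol%), LiCl, 1,4-dioxane, 80 °C; then 2 M HCl, MeOH/THF, 50 °C
Reagents that add atoms: tributyl(1-ethoxyethenyl)stannane, CCCC[Sn](CCCC)(CCCC)C(=C)OCC; water, O
Why: Site-selective Stille coupling, in which oxidative addition to zerovalent palladium should prefer the C6 triflate (one free ortho position) over the C5 triflate wedged between it and the pyran ring; acid then hydrolyses enol ether 14 to ketone 15 and cleaves the methoxymethyl ether while no acid-sensitive prenyl group is present.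

Step 8
Reactants: 16 6-acetyl-8-hydroxy-2,2-dimethyl-2H-chromen-5-yl trifluoromethanesulfonate
Product: 17 1-[8-hydroxy-2,2-dimethyl-5-(3-methylbut-2-en-1-yl)-2H-chromen-6-yl]ethan-1-one
Conditions: tributyl(3-methylbut-2-en-1-yl)stannane, Pd(PPh3)4 (5 mol%), LiCl, DMF, 90 °C
Reagents that add atoms: tributyl(3-methylbut-2-en-1-yl)stannane, CCCC[Sn](CCCC)(CCCC)CC=C(C)C
Why: Stille coupling of the remaining, ketone-activated aryl triflate; reductive elimination from the less hindered σ-allylpalladium species should give the linear prenyl arene.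

Step 9
Reactants: 18 2,4-dihydroxybenzaldehyde
Product: 19 2-hydroxy-4-[(3-methylbut-2-en-1-yl)oxy]benzaldehyde
Conditions: 1-bromo-3-methylbut-2-ene, K2CO3, acetone, rt
Reagents that add atoms: 1-bromo-3-methylbut-2-ene, CC(C)=CCBr
Why: Williamson etherification, selective for the 4-hydroxyl group because the 2-hydroxyl group is hydrogen-bonded to the formyl group and less acidic.

Step 10
Reactants: 17 1-[8-hydroxy-2,2-dimethyl-5-(3-methylbut-2-en-1-yl)-2H-chromen-6-yl]ethan-1-one; 19 2-hydroxy-4-[(3-methylbut-2-en-1-yl)oxy]benzaldehyde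
Product: 21 (2E)-1-[8-hydroxy-2,2-dimethyl-5-(3-methylbut-2-en-1-yl)-2H-chromen-6-yl]-3-{2-hydroxy-4-[(3-methylbut-2-en-1-yl)oxy]phenyl}prop-2-en-1-one, via aldol adduct 20 (not isolated)
Conditions: KOH, EtOH/H2O, rt; then AcOH
Reagents that add atoms: none
Why: Claisen–Schmidt aldol condensation through aldol 20; the ethers and the chromene are base-stable and dehydration gives the conjugated E-enone.

Step 11
Reactants: 21 (2E)-1-[8-hydroxy-2,2-dimethyl-5-(3-methylbut-2-en-1-yl)-2H-chromen-6-yl]-3-{2-hydroxy-4-[(3-methylbut-2-en-1-yl)oxy]phenyl}prop-2-en-1-one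
Product: 23 (1R)-1-[8-hydroxy-2,2-dimethyl-5-(3-methylbut-2-en-1-yl)-2H-chromen-6-yl]-3-{2-hydroxy-4-[(3-methylbut-2-en-1-yl)oxy]phenyl}propan-1-ol, via saturated ketone 22 (not isolated)
Conditions: RuCl(p-cymene)[(R,R)-TsDPEN] (3 mol%), HCO2H/Et3N (5:2), EtOAc, 40 °C
Reagents that add atoms: none
Why: Asymmetric transfer hydrogenation, in which the ruthenium hydride first reduces the conjugated C=C bond to ketone 22 and then the aryl ketone through the six-membered metal–ligand bifunctional transition state, the (R,R)-ligand setting the R configuration, while isolated and styrenic alkenes are not reduced.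

Step 12
Reactants: 23 (1R)-1-[8-hydroxy-2,2-dimethyl-5-(3-methylbut-2-en-1-yl)-2H-chromen-6-yl]-3-{2-hydroxy-4-[(3-methylbut-2-en-1-yl)oxy]phenyl}propan-1-ol
Product: 24 6-{(2S)-7-[(3-methylbut-2-en-1-yl)oxy]-3,4-dihydro-2H-chromen-2-yl}-2,2-dimethyl-5-(3-methylbut-2-en-1-yl)-2H-chromen-8-ol
Conditions: PPh3, DIAD, THF (0.02 M), 0 °C to rt
Reagents that add atoms: none
Why: Intramolecular Mitsunobu etherification, in which the ring-A phenol displaces the activated benzylic alcohol in a 6-exo-tet SN2 reaction with inversion (R carbinol to 2S flavan); the ring-B phenol cannot reach the carbinol carbon and dilution suppresses its intermolecular reaction.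

Step 13
Reactants: 24 6-{(2S)-7-[(3-methylbut-2-en-1-yl)oxy]-3,4-dihydro-2H-chromen-2-yl}-2,2-dimethyl-5-(3-methylbut-2-en-1-yl)-2H-chromen-8-ol
Product: 26 Kazinol H, via cyclohexadienone 25 (not isolated)
Conditions: EtOH/H2O (4:1), 130 °C, sealed tube, degassed
Reagents that add atoms: none
Why: Aromatic Claisen rearrangement ([3,3]-sigmatropic) of the aryl prenyl ether and tautomerisation of dienone 25; the allyl unit is inverted to the 1,1-dimethylallyl group, C6 should be preferred over C8 (which lies between two oxygen substituents and would have to carry the quaternary carbon), and the C2 stereocentre is not touched.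

**Compound list**

1 | 3,4,5-tris(benzyloxy)benzaldehyde | O=Cc1cc(OCc2ccccc2)c(OCc2ccccc2)c(OCc2ccccc2)c1 | starting material
2 | 3,4,5-tris(benzyloxy)phenyl formate | O=COc1cc(OCc2ccccc2)c(OCc2ccccc2)c(OCc2ccccc2)c1 | intermediate
3 | 3,4,5-tris(benzyloxy)phenol | Oc1cc(OCc2ccccc2)c(OCc2ccccc2)c(OCc2ccccc2)c1 | intermediate
4 | 1,2,3-tris(benzyloxy)-5-(methoxymethoxy)benzene | COCOc1cc(OCc2ccccc2)c(OCc2ccccc2)c(OCc2ccccc2)c1 | intermediate
5 | [2,3,4-tris(benzyloxy)-6-(methoxymethoxy)phenyl]lithium | COCOc1cc(OCc2ccccc2)c(OCc2ccccc2)c(OCc2ccccc2)c1[Li] | intermediate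
6 | [2,3,4-tris(benzyloxy)-6-(methoxymethoxy)phenyl]trimethylsilane | COCOc1cc(OCc2ccccc2)c(OCc2ccccc2)c(OCc2ccccc2)c1[Si](C)(C)C | intermediate
7 | 5-(methoxymethoxy)-4-(trimethylsilyl)benzene-1,2,3-triol | COCOc1cc(O)c(O)c(O)c1[Si](C)(C)C | intermediate
8 | 5-(methoxymethoxy)-4-(trimethylsilyl)benzene-1,2,3-triyl tris(trifluoromethanesulfonate) | COCOc1cc(OS(=O)(=O)C(F)(F)F)c(OS(=O)(=O)C(F)(F)F)c(OS(=O)(=O)C(F)(F)F)c1[Si](C)(C)C | intermediate
9 | 3-methylbut-2-enal | CC(C)=CC=O | starting material
10 | 3-(methoxymethoxy)-5,6-bis(trifluoromethylsulfonyloxy)-1,2-didehydrobenzene (aryne) | COCOC1=CC(OS(=O)(=O)C(F)(F)F)=C(OS(=O)(=O)C(F)(F)F)C#C1 | intermediate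
11 | 6-(methoxymethoxy)-2-(2-methylprop-1-en-1-yl)-2H-benzo[b]oxete-3,4-diyl bis(trifluoromethanesulfonate), racemic | COCOc1cc(OS(=O)(=O)C(F)(F)F)c(OS(=O)(=O)C(F)(F)F)c2c1OC2C=C(C)C | intermediate
12 | 5-(methoxymethoxy)-3-(3-methylbut-2-en-1-ylidene)-4-oxocyclohexa-1,5-diene-1,2-diyl bis(trifluoromethanesulfonate) | COCOC1=CC(OS(=O)(=O)C(F)(F)F)=C(OS(=O)(=O)C(F)(F)F)C(=CC=C(C)C)C1=O | intermediate
13 | 8-(methoxymethoxy)-2,2-dimethyl-2H-chromene-5,6-diyl bis(trifluoromethanesulfonate) | COCOc1cc(OS(=O)(=O)C(F)(F)F)c(OS(=O)(=O)C(F)(F)F)c2c1OC(C)(C)C=C2 | intermediate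
14 | 6-(1-ethoxyethenyl)-8-(methoxymethoxy)-2,2-dimethyl-2H-chromen-5-yl trifluoromethanesulfonate | CCOC(=C)c1cc(OCOC)c2c(c1OS(=O)(=O)C(F)(F)F)C=CC(C)(C)O2 | intermediate
15 | 6-acetyl-8-(methoxymethoxy)-2,2-dimethyl-2H-chromen-5-yl trifluoromethanesulfonate | CC(=O)c1cc(OCOC)c2c(c1OS(=O)(=O)C(F)(F)F)C=CC(C)(C)O2 | intermediate
16 | 6-acetyl-8-hydroxy-2,2-dimethyl-2H-chromen-5-yl trifluoromethanesulfonate | CC(=O)c1cc(O)c2c(c1OS(=O)(=O)C(F)(F)F)C=CC(C)(C)O2 | intermediate
17 | 1-[8-hydroxy-2,2-dimethyl-5-(3-methylbut-2-en-1-yl)-2H-chromen-6-yl]ethan-1-one | CC(=O)c1cc(O)c2c(c1CC=C(C)C)C=CC(C)(C)O2 | intermediate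
18 | 2,4-dihydroxybenzaldehyde | O=Cc1ccc(O)cc1O | starting material
19 | 2-hydroxy-4-[(3-methylbut-2-en-1-yl)oxy]benzaldehyde | O=Cc1ccc(OCC=C(C)C)cc1O | intermediate
20 | 3-hydroxy-1-[8-hydroxy-2,2-dimethyl-5-(3-methylbut-2-en-1-yl)-2H-chromen-6-yl]-3-{2-hydroxy-4-[(3-methylbut-2-en-1-yl)oxy]phenyl}propan-1-one, racemic | O=C(CC(O)c1ccc(OCC=C(C)C)cc1O)c1cc(O)c2c(c1CC=C(C)C)C=CC(C)(C)O2 | intermediate
21 | (2E)-1-[8-hydroxy-2,2-dimethyl-5-(3-methylbut-2-en-1-yl)-2H-chromen-6-yl]-3-{2-hydroxy-4-[(3-methylbut-2-en-1-yl)oxy]phenyl}prop-2-en-1-one | O=C(/C=C/c1ccc(OCC=C(C)C)cc1O)c1cc(O)c2c(c1CC=C(C)C)C=CC(C)(C)O2 | intermediate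
22 | 1-[8-hydroxy-2,2-dimethyl-5-(3-methylbut-2-en-1-yl)-2H-chromen-6-yl]-3-{2-hydroxy-4-[(3-methylbut-2-en-1-yl)oxy]phenyl}propan-1-one | O=C(CCc1ccc(OCC=C(C)C)cc1O)c1cc(O)c2c(c1CC=C(C)C)C=CC(C)(C)O2 | intermediate
23 | (1R)-1-[8-hydroxy-2,2-dimethyl-5-(3-methylbut-2-en-1-yl)-2H-chromen-6-yl]-3-{2-hydroxy-4-[(3-methylbut-2-en-1-yl)oxy]phenyl}propan-1-ol | O[C@H](CCc1ccc(OCC=C(C)C)cc1O)c1cc(O)c2c(c1CC=C(C)C)C=CC(C)(C)O2 | intermediate
24 | 6-{(2S)-7-[(3-methylbut-2-en-1-yl)oxy]-3,4-dihydro-2H-chromen-2-yl}-2,2-dimethyl-5-(3-methylbut-2-en-1-yl)-2H-chromen-8-ol | CC(C)=CCOc1ccc2c(c1)O[C@H](c1cc(O)c3c(c1CC=C(C)C)C=CC(C)(C)O3)CC2 | intermediate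
25 | (2S)-2-[8-hydroxy-2,2-dimethyl-5-(3-methylbut-2-en-1-yl)-2H-chromen-6-yl]-6-(2-methylbut-3-en-2-yl)-2,3,4,6-tetrahydro-7H-chromen-7-one (C6 unassigned) | O=C1C=C2O[C@H](c3cc(O)c4c(c3CC=C(C)C)C=CC(C)(C)O4)CCC2=CC1C(C)(C)C=C | intermediate
26 | Kazinol H, 6-[(2S)-7-hydroxy-6-(2-methylbut-3-en-2-yl)-3,4-dihydro-2H-chromen-2-yl]-2,2-dimethyl-5-(3-methylbut-2-en-1-yl)-2H-chromen-8-ol | C=CC(C)(C)c1cc2c(cc1O)O[C@H](c1cc(O)c3c(c1CC=C(C)C)C=CC(C)(C)O3)CC2 | target

**Step count**

Total steps: 13. Longest linear sequence: 12 steps (steps 1 to 8, then 10 to 13); step 9 is the one-step side branch.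

**Steps most likely to fail**

Step 6. The oxygen may add to C3' as well as C4', because the acetal oxygen at C5' opposes the triflyloxy bias. The enal may also be deprotonated at its γ-methyl groups by fluoride and self-condense, or quinone methide 12 may be intercepted by a second aryne. The fallback sets out from 8: the same aryne 10 is generated with CsF in N,N-dimethylformamide/MeCN. The formamide oxygen is a stronger, non-enolisable nucleophile whose additions follow aryne polarisation closely; it inserts its C=O group, and aqueous work-up should give 3-formyl-4-hydroxy-5-(methoxymethoxy)-1,2-phenylene bis(trifluoromethanesulfonate) F1, from which a minor regioisomer could be removed by crystallisation. Addition of 2-methylprop-1-enylmagnesium bromide (THF, −78 °C) should give 4-hydroxy-3-(1-hydroxy-3-methylbut-2-en-1-yl)-5-(methoxymethoxy)-1,2-phenylene bis(trifluoromethanesulfonate) F2. Warming F2 with pyridinium p-toluenesulfonate in toluene dehydrates it to quinone methide 12, which electrocyclises to 13, where the route is rejoined.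

Step 7. Oxidative addition may not discriminate between the two triflates of 13, or the second triflate may couple as well. The fallback sets out from 8 and moves the Stille coupling with tributyl(1-ethoxyethenyl)stannane (Pd(PPh3)4, LiCl, 1,4-dioxane, 70 °C, neutral work-up) ahead of the annulation. In 8 only the outer triflate has a free ortho position; the middle one is flanked on both sides and lies para to the acetal oxygen, and the third is shielded by the silyl group. The coupling should therefore give 3-(1-ethoxyethenyl)-5-(methoxymethoxy)-6-(trimethylsilyl)-1,2-phenylene bis(trifluoromethanesulfonate) F3. F3 is then treated with CsF and 9 as in step 6 to give enol ether 14, at which the route is rejoined; the acid treatment of step 7 then gives 16.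

Step 11. Hydride may add 1,2 to the electron-rich enone, giving an allylic alcohol that can cyclise onto the ring-A phenol, or the cascade may stall at ketone 22. The fallback sets out from 21: conjugate reduction with the copper hydride hexamer [(Ph3P)CuH]6 (catalytic, with polymethylhydrosiloxane, toluene, rt) should give ketone 22, now isolated. Corey–Bakshi–Shibata reduction with (S)-2-methyl-CBS-oxazaborolidine and catecholborane (toluene, −78 °C; catecholborane spares the alkenes) should then give the R alcohol 23, where the route is rejoined.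

Further compounds
F1 | step 6 | 3-formyl-4-hydroxy-5-(methoxymethoxy)-1,2-phenylene bis(trifluoromethanesulfonate) | COCOc1cc(OS(=O)(=O)C(F)(F)F)c(OS(=O)(=O)C(F)(F)F)c(C=O)c1O
F2 | step 6 | 4-hydroxy-3-(1-hydroxy-3-methylbut-2-en-1-yl)-5-(methoxymethoxy)-1,2-phenylene bis(trifluoromethanesulfonate), racemic | COCOc1cc(OS(=O)(=O)C(F)(F)F)c(OS(=O)(=O)C(F)(F)F)c(C(O)C=C(C)C)c1O
F3 | step 7 | 3-(1-ethoxyethenyl)-5-(methoxymethoxy)-6-(trimethylsilyl)-1,2-phenylene bis(trifluoromethanesulfonate) | CCOC(=C)c1cc(OCOC)c([Si](C)(C)C)c(OS(=O)(=O)C(F)(F)F)c1OS(=O)(=O)C(F)(F)F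
F0 | step 11 | none | none
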